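## Plan

Numbering (eudesmane): ring A = C1–C2–C3–C4–C5–C10, ring B = C5–C6–C7–C8–C9–C10; C14 on C10, C15 on C4, isopropylidene carbon C11 on C7, ketone at C8.
Cuts: first the two acyl–oxygen bonds (acetyl–O4, then 2-methylbutanoyl–O3), then in one operation the ring-fusion bond C5–C10 and the tertiary C4–O bond, and last the allylic C3–O bond.
Enabling feature: C5–C10 is common to rings A and B and links the methyl-bearing quaternary C10 (next to a plain C1H2) to C5, the neighbour of the methyl- and oxygen-bearing C4. Undoing it leaves an (E,E)-cyclodeca-1(10),4-diene whose C8 ketone and C7=C11 isopropylidene are those of germacrone.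
Forward: the ten-membered ring is bought as germacrone. C3 is hydroxylated, resolved and silylated, one transannular bond then makes rings A and B together, and the esters go on last, secondary before tertiary.
Stereochemistry: C3 comes from an enzymatic resolution. C10, C5 and C4 are relayed from C3 through the chair–chair closure and anti addition to the E alkene, which gives the diequatorial 3β,4α-dioxygen pattern that diaxial epoxide opening cannot. C2′ is bought with the (R)-acid.

Key step: step 4

Remark: the ring conformers of germacrone and its C3 derivatives are taken to interconvert quickly at room temperature, so C3 is the only fixed stereo-element before the cyclisation. All work on the ten-membered ring is kept below about 60 °C to avoid the Cope rearrangement of the cyclodeca-1,5-diene.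

## Route

Step 1
Reactants: 1 germacrone; 2 tert-butyl hydroperoxide
Product: 3 (±)-(1(10)E,4E)-3-hydroxygermacra-1(10),4,7(11)-trien-8-one
Conditions: SeO2 (0.3 equiv), t-BuOOH (5.5 M in decane, 2.5 equiv), CH2Cl2, 0 °C → rt
Reagents that add atoms: tert-butyl hydroperoxide, CC(C)(C)OO (its oxygen atom is passed on by the SeO2 catalyst)
Why: The Riley allylic hydroxylation in its SeO2-catalysed, t-BuOOH-driven form (ene reaction, then [2,3]-sigmatropic shift) should engage C4=C5, the most electron-rich of the three alkenes because C1=C10 lies β,γ to the ketone and C7=C11 is conjugated with it, and should oxidise the ring methylene at the substituted terminus that stands trans to C6, which is C3, with return of the E alkene; 1 is achiral, so C3 arises racemic.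

Step 2
Reactants: 3 (±)-3-hydroxygermacrone
Product: 4 (3S)-3-hydroxygermacrone
Conditions: immobilised Burkholderia cepacia lipase, vinyl acetate (3 equiv), MTBE, 30 °C, stopped just past half conversion; chromatography
Reagents that add atoms: none
Why: Lipase-catalysed kinetic resolution by irreversible acyl transfer is well known for 2-substituted cycloalk-2-en-1-ols, and by the Kazlauskas size rule (large group = branched C4 alkenyl side, medium group = C2H2) the enzyme should acetylate the 3R alcohol and leave the 3S alcohol 4, which chromatography separates from the acetate.

Step 3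
Reactants: 4 (3S)-3-hydroxygermacrone; 5 tert-butyl(chloro)diphenylsilane
Product: 6 (3S)-3-(tert-butyldiphenylsilyloxy)germacrone
Conditions: TBDPSCl (1.3 equiv), imidazole (2.5 equiv), DMF, rt
Reagents that add atoms: tert-butyl(chloro)diphenylsilane, CC(C)(C)[Si](Cl)(c1ccccc1)c1ccccc1
Why: Imidazole-promoted silylation takes place at oxygen and leaves C3 untouched, and this silyl ether is chosen because it withstands aqueous acid, has a poorly donating oxygen, cannot bridge to C4 or wander to O4 as an ester could, and is bulky.

Step 4
Reactants: 6 (3S)-3-(tert-butyldiphenylsilyloxy)germacrone; 7 water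
Product: 9 (3S,4S,5R,10R)-3-(tert-butyldiphenylsilyloxy)-4-hydroxyeudesm-7(11)-en-8-one, via eudesm-4-yl cation 8 (not isolated)
Conditions: HClO4 (aq., about 1 M in the mixture), 1,4-dioxane/H2O 4:1, 0 °C → rt
Reagents that add atoms: water, O
Why: A proton adds to C1 from the outside of the ring while C5 of the facing C4=C5 alkene bonds to C10 across the ring, which leaves the tertiary C4 cation 8, and water then ends the sequence at C4. The closest known reaction type is the acid-promoted transannular cation–olefin cyclisation–hydration of (E,E)-germacra-1(10),4-dienes, germacrone among them, to trans-eudesmanes. The one new bond divides the ten-membered ring into two six-membered rings, 6-endo-trig for ring A (C4 and C5 both lie in it) and 6-exo-trig for ring B (only C5 lies in it), each through a chair-like array. C10 and C5 are set by the crossed face-to-face arrangement of the two E alkenes, which holds C14 and C15 on one face and H5 on the other and so gives the trans fusion, and C4 is set by anti addition across the E C4=C5 alkene, water entering opposite to the new bond and away from axial C14 to give the equatorial 4α-OH with C15 axial. The absolute sense comes from C3, because of the two mirror-related crossed conformers only one places the bulky silyloxy group equatorial in the nascent ring A chair, and for 3S this one leads to 4S,5R,10R. The step needs protonation at C1 rather than C5, capture rather than proton loss and an intact C3–O bond, and these are secured by the allylic oxygen that lowers the basicity of C4=C5 (whose own Markovnikov protonation has no productive transannular outlet), by the large excess of water beside a non-nucleophilic counter-ion, by the acid-stable and non-participating silyl ether, and by the electron-poor nature of the conjugated C7=C11 alkene.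

Step 5
Reactants: 9 3β-silyloxy-4α-hydroxyeudesmenone
Product: 10 (3S,4S,5R,10R)-3,4-dihydroxyeudesm-7(11)-en-8-one
Conditions: Bu4NF (3 equiv), AcOH (3 equiv), THF, rt → 40 °C
Reagents that add atoms: none
Why: Fluoride-driven cleavage of the Si–O bond, buffered with acetic acid so that basic fluoride does not deconjugate the enone, frees the C3 alcohol without touching any stereocentre.

Step 6
Reactants: 10 3β,4α-diol; 11 (R)-2-methylbutanoic acid
Product: 13 (3S,4S,5R,10R)-4-hydroxy-8-oxoeudesm-7(11)-en-3-yl (2R)-2-methylbutanoate, via O-acylisourea 12 (not isolated)
Conditions: DCC (1.3 equiv), DMAP (0.1 equiv), CH2Cl2, 0 °C → rt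
Reagents that add atoms: (R)-2-methylbutanoic acid, CC[C@@H](C)C(=O)O
Why: The Steglich esterification should acylate only the equatorial secondary C3 alcohol because the tertiary C4 alcohol reacts far more slowly, C3 keeps its configuration since its C–O bond is not broken, and the low temperature and catalytic DMAP loading guard the α-stereocentre of the acid, which is the source of C2′.

Step 7
Reactants: 13 3β-ester-4α-alcohol; 14 acetic anhydride
Product: 15 3β-[(2R)-2-methylbutanoyloxy]-4α-acetoxyeudesm-7(11)-en-8-one (CNP0111007.1)
Conditions: Ac2O (5 equiv), Et3N (6 equiv), DMAP (0.5 equiv), CH2Cl2, 40 °C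
Reagents that add atoms: acetic anhydride, CC(=O)OC(C)=O
Why: DMAP-catalysed acylation through the N-acetylpyridinium ion is the standard way to esterify tertiary alcohols under basic, non-ionising conditions, so the C4–O bond and with it the 4α configuration stay intact, and neither elimination nor migration of the C3 ester is expected.

## Compound list

1 | germacrone, (1(10)E,4E)-germacra-1(10),4,7(11)-trien-8-one | O=C1C/C(C)=C/CC/C(C)=C/CC1=C(C)C | starting material
2 | tert-butyl hydroperoxide | CC(C)(C)OO | starting material
3 | (±)-3-hydroxygermacrone, racemic at C3, both ring alkenes E | OC1C/C=C(C)/CC(=O)C(=C(C)C)C/C=C1\C | intermediate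
4 | (3S)-3-hydroxygermacrone | O[C@H]1C/C=C(C)/CC(=O)C(=C(C)C)C/C=C1\C | intermediate
5 | tert-butyl(chloro)diphenylsilane | CC(C)(C)[Si](Cl)(c1ccccc1)c1ccccc1 | starting material
6 | (3S)-3-(tert-butyldiphenylsilyloxy)germacrone | CC(C)(C)[Si](c1ccccc1)(c1ccccc1)O[C@H]1C/C=C(C)/CC(=O)C(=C(C)C)C/C=C1\C | intermediate
7 | water | O | starting material
8 | 3β-(tert-butyldiphenylsilyloxy)-8-oxoeudesm-7(11)-en-4-yl cation (5α-H, 10β-methyl, trans-fused) | CC(C)(C)[Si](c1ccccc1)(c1ccccc1)O[C@H]1CC[C@]2(C)CC(=O)C(=C(C)C)C[C@H]2[C+]1C | intermediate
9 | 3β-(tert-butyldiphenylsilyloxy)-4α-hydroxyeudesm-7(11)-en-8-one (3S,4S,5R,10R; both oxygens equatorial, C14 and C15 axial β, H5 α) | CC(C)(C)[Si](c1ccccc1)(c1ccccc1)O[C@H]1CC[C@]2(C)CC(=O)C(=C(C)C)C[C@H]2[C@]1(C)O | intermediate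
10 | 3β,4α-dihydroxyeudesm-7(11)-en-8-one | O[C@H]1CC[C@]2(C)CC(=O)C(=C(C)C)C[C@H]2[C@]1(C)O | intermediate
11 | (R)-2-methylbutanoic acid | CC[C@@H](C)C(=O)O | starting material
12 | O-[(2R)-2-methylbutanoyl]-N,N'-dicyclohexylisourea | CC[C@@H](C)C(=O)OC(=NC1CCCCC1)NC1CCCCC1 | intermediate
13 | 3β-[(2R)-2-methylbutanoyloxy]-4α-hydroxyeudesm-7(11)-en-8-one | CC[C@@H](C)C(=O)O[C@H]1CC[C@]2(C)CC(=O)C(=C(C)C)C[C@H]2[C@]1(C)O | intermediate
14 | acetic anhydride | CC(=O)OC(C)=O | starting material
15 | 3β-[(2R)-2-methylbutanoyloxy]-4α-acetoxyeudesm-7(11)-en-8-one (3S,4S,5R,10R,2′R) | CC[C@@H](C)C(=O)O[C@H]1CC[C@]2(C)CC(=O)C(=C(C)C)C[C@H]2[C@]1(C)OC(C)=O | target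

## Step count and risks

Total steps: 7. Longest linear sequence: 7 steps (1 → 3 → 4 → 6 → 9 → 10 → 13 → 15).

**Risk 1 (step 4).**
- Before water arrives, the C4 cation may lose a proton (from C3, C5 or C15) or take up a 1,2-hydride shift from C3.
- The inductively deactivated C4=C5 alkene may close so slowly that desilylation or allylic ionisation at C3 sets in.
- Allylic 1,2-strain between the silyloxy group and C15 may weaken the choice between the two crossed conformers, which means poor facial selectivity relative to C3.

The fallback replaces the proton by a soft metal electrophile. Setting out from 6, the divalent mercury salt Hg(OCOCF3)2 (THF/H2O, −20 °C) should attack C1 of the more electron-rich C1=C10 alkene. This should trigger the same C5–C10 closure and water capture at C4, without strong acid and at a temperature at which conformer choice and capture should be sharper. The product should be 1β-(trifluoroacetoxymercurio)-3β-(tert-butyldiphenylsilyloxy)-4α-hydroxyeudesm-7(11)-en-8-one F1. Bu3SnH (toluene, 0 °C → rt) should then exchange mercury for hydrogen through the C1 radical and leave the ketone alone, so the route is rejoined at 9.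

**Risk 2 (step 1).** Site selectivity may be poor. The ene reaction may start at C1=C10, the methyl groups C15 or C14 may be oxidised instead of C3, and the alcohol may be oxidised further. The fallback leaves reagent control for enzyme control. Setting out from 1, a whole-cell hydroxylation with a filamentous fungus of the Aspergillus niger type (resting cells, phosphate buffer, 28 °C) is used, with strains screened for attack at C3. This relies on cytochrome P450 C–H hydroxylation, in which the binding pocket rather than alkene nucleophilicity picks the allylic ring methylene. The material comes back at 3 and passes through step 2 whatever its enantiomeric composition. Further compounds on this way: none F0.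

**Risk 3 (step 2).** The enzyme may discriminate poorly between the enantiomers, because both flanks of the carbinol are long ring chains, and half of the material is lost in any case. The fallback exchanges resolution for asymmetric reduction. Setting out from 3, Dess–Martin periodinane (NaHCO3, CH2Cl2, 0 °C) should give (1(10)E,4E)-germacra-1(10),4,7(11)-triene-3,8-dione F2. A Corey–Bakshi–Shibata reduction follows, with (R)-2-methyl-CBS-oxazaborolidine (0.2 equiv) and catecholborane in toluene at −78 °C. It should treat the α-methyl alkenyl side (C4) as the large group and deliver the 3S alcohol. The C8 ketone, flanked by the tetrasubstituted isopropylidene, should react more slowly. The route is rejoined at 4.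

## Further compounds

F1 | step 4 | 1β-(trifluoroacetoxymercurio)-3β-(tert-butyldiphenylsilyloxy)-4α-hydroxyeudesm-7(11)-en-8-one | CC(C)(C)[Si](c1ccccc1)(c1ccccc1)O[C@H]1C[C@@H]([Hg]OC(=O)C(F)(F)F)[C@]2(C)CC(=O)C(=C(C)C)C[C@H]2[C@]1(C)O
F0 | step 1 | none | none
F2 | step 2 | (1(10)E,4E)-germacra-1(10),4,7(11)-triene-3,8-dione | O=C1C/C=C(C)/CC(=O)C(=C(C)C)C/C=C1\C
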